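**Plan**

- Retrosynthesis, in order: the two aryl acetate O–C(O) bonds (phenol masks); the carbinol C–H bond, back to a 3-aroyl ketone; the exocyclic C5=CH bond, back to a furan-2(5H)-one plus an aryl aldehyde; the ring C3=C4 bond together with the aroyl C=O, back to an alkyne and a ketone held in one phenacyl 3-arylpropiolate; then the ester O–CH2 bond, the alkyne–CO2H bond and the alkyne carbon–carbon triple bond (from an aldehyde).
- Enabling feature: ArCH(OH)–C3=C4(Ar') of the furanone ring is a reduced 2-acyl-alkene, the product pattern of an alkyne–carbonyl metathesis. The lactone atoms C2–O1–C5 are a three-atom ester tether that places alkyne carbon C3 and ketone carbon C4 in a five-membered array.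
- Forward: two aromatic fragments are joined as an open-chain ester; the furanone ring (the only ring made) closes by C3–C4 bond formation; the arylidene is then condensed onto C5 and the ketone is reduced.
- Stereochemistry: the Z alkene arises under thermodynamic control in the condensation. The single stereocentre comes from a catalyst-controlled oxazaborolidine (CBS) reduction of the aroyl ketone. The acetates keep both para oxygens electron-poor, so the carbinol cannot ionise before the last, cold basic step.

Key step: step 6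

Assumption: in the oxazaborolidine reduction the coplanar 3,5-dibromo-4-methoxyphenyl group is taken as the large ketone substituent and the twisted, fully substituted furanone carbon C3 as the small one, as for diaryl ketones with one twisted ring.

**Route**

Step 1
Reactants: 1 3,5-dibromo-4-methoxybenzaldehyde
Product: 3 1,3-dibromo-5-ethynyl-2-methoxybenzene, via diazoalkene 2 (not isolated)
Conditions: dimethyl (1-diazo-2-oxopropyl)phosphonate (1.3 equiv), K2CO3 (2 equiv), MeOH, 0 °C to rt
Reagents that add atoms: dimethyl (1-diazo-2-oxopropyl)phosphonate, CC(=O)C(=[N+]=[N-])P(=O)(OC)OC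
Why: Seyferth–Gilbert homologation in the Ohira–Bestmann variant: the diazomethylphosphonate anion released by methanolysis olefinates the aldehyde, and the diazoalkene loses N2 to a carbene that gives the alkyne by 1,2-shift; the carbonate base leaves the aryl bromides untouched.

Step 2
Reactants: 3 1,3-dibromo-5-ethynyl-2-methoxybenzene
Product: 5 3-(3,5-dibromo-4-methoxyphenyl)prop-2-ynoic acid, via lithium acetylide 4 (not isolated)
Conditions: LiN(SiMe3)2 (1.1 equiv), THF, −78 °C; CO2 (gas), −78 °C to rt; aq. HCl
Reagents that add atoms: carbon dioxide, O=C=O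
Why: Deprotonation of the terminal alkyne and carboxylation of the acetylide; a silylamide base, unlike an alkyllithium, cannot undergo halogen–lithium exchange with the aryl bromides.

Step 3
Reactants: 6 1-(3-bromo-4-hydroxyphenyl)ethan-1-one
Product: 7 4-acetyl-2-bromophenyl acetate
Conditions: Ac2O, pyridine, DMAP (cat.), CH2Cl2, rt
Reagents that add atoms: acetic anhydride, CC(=O)OC(C)=O
Why: Nucleophile-catalysed O-acetylation of the phenol; the acetate masks the phenol and, being electron-withdrawing, raises the electrophilicity of the para carbonyl group for step 6.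

Step 4
Reactants: 7 4-acetyl-2-bromophenyl acetate
Product: 8 2-bromo-4-(bromoacetyl)phenyl acetate
Conditions: Br2 (1.0 equiv), CHCl3, 0 °C to rt
Reagents that add atoms: bromine, BrBr
Why: Acid-catalysed α-bromination of the aryl methyl ketone through its enol; the ring is deactivated by acyl, bromo and acetoxy groups, so substitution should stay on the side chain.

Step 5
Reactants: 5 3-(3,5-dibromo-4-methoxyphenyl)prop-2-ynoic acid; 8 2-bromo-4-(bromoacetyl)phenyl acetate
Product: 9 2-(4-acetoxy-3-bromophenyl)-2-oxoethyl 3-(3,5-dibromo-4-methoxyphenyl)prop-2-ynoate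
Conditions: KHCO3 (1.2 equiv), DMF, rt
Reagents that add atoms: none
Why: SN2 O-alkylation of the potassium carboxylate by the phenacyl bromide (standard phenacyl ester formation); hydrogencarbonate is too weak to cleave the aryl acetate or to ionise the ketone methylene.

Step 6
Reactants: 9 2-(4-acetoxy-3-bromophenyl)-2-oxoethyl 3-(3,5-dibromo-4-methoxyphenyl)prop-2-ynoate
Product: 11 2-bromo-4-[4-(3,5-dibromo-4-methoxybenzoyl)-5-oxo-2,5-dihydrofuran-3-yl]phenyl acetate, via fused oxete 10 (not isolated)
Conditions: Tf2NH (20 mol %), 1,2-dichloroethane (0.02 M), 70 °C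
Reagents that add atoms: none
Why: Proposed new method: protonation of the aryl ketone lets the ester-bound alkyne carbon (the future C3) attack the ketone carbon (C4) while the positive charge growing on the aryl-bearing alkyne carbon is taken up by the ketone oxygen, an asynchronous [2+2] addition that gives the fused 2H-oxete 10; 4π-electrocyclic opening of 10 then delivers the ring C3=C4 bond and the exocyclic aroyl C=O in one isomerisation that sets nothing free. The closest known reaction type is the Brønsted or Lewis acid-catalysed intramolecular alkyne–carbonyl metathesis of ketones tethered to aryl alkynes, which gives 2-acylcycloalkenes and 3-acyl-2H-chromenes; new here is an alkynoate as the alkyne partner with its own ester group as the tether, so that the ring closed is an α,β-unsaturated γ-lactone. The lactone ring closes in the 5-exo-dig mode (only C3 of the alkyne enters the ring, and the ester must pass through its s-cis rotamer as in every butenolide closure of an α-acyloxy ketone), the transient oxete is a second, four-membered closure, and no stereocentre is formed. The step needs C3–C4 bonding to win over addition of the enol of the OCH2C(=O) unit to the alkynoate and over intermolecular reaction: the five-atom array C3–C2–O1–C5–C4 allows only this closure, the regiochemistry puts the cationic character on the benzylic alkyne carbon and not next to the ester carbonyl, and the base-free, dilute medium keeps the methylene un-ionised. The ketone is engaged in preference to the ester carbonyls because it is the more basic and the only one that can end as a ring alkene, and adventitious water would lead by alkyne hydration and acid-catalysed aldol condensation to the same product 11.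

Step 7
Reactants: 12 3-bromo-4-hydroxybenzaldehyde
Product: 13 2-bromo-4-formylphenyl acetate
Conditions: Ac2O, pyridine, DMAP (cat.), CH2Cl2, 0 °C to rt
Reagents that add atoms: acetic anhydride, CC(=O)OC(C)=O
Why: Nucleophile-catalysed O-acetylation of the phenol, giving the same mask as on the other ring and a more electrophilic aldehyde for step 8.

Step 8
Reactants: 11 2-bromo-4-[4-(3,5-dibromo-4-methoxybenzoyl)-5-oxo-2,5-dihydrofuran-3-yl]phenyl acetate; 13 2-bromo-4-formylphenyl acetate
Product: 16 2-bromo-4-{(Z)-[3-(4-acetoxy-3-bromophenyl)-4-(3,5-dibromo-4-methoxybenzoyl)-5-oxofuran-2(5H)-ylidene]methyl}phenyl acetate, via silyloxyfuran 14 (not isolated), via silylated aldol adduct 15 (not isolated)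
Conditions: TBSOTf (1.3 equiv), iPr2NEt (3 equiv), CH2Cl2, 0 °C to rt; then DBU (2 equiv), rt
Reagents that add atoms: none
Why: Vinylogous Mukaiyama aldol addition of the 2-silyloxyfuran at C5 to the aldehyde, then DBU-induced E1cB loss of silanol (the furanone–aldehyde condensation used for 5-arylidene butenolides); the Z alkene is the thermodynamic isomer because the E isomer would press the arylidene ring against the C4 aryl group, and these conditions spare the aryl acetates that a secondary amine would cleave.

Step 9
Reactants: 16 2-bromo-4-{(Z)-[3-(4-acetoxy-3-bromophenyl)-4-(3,5-dibromo-4-methoxybenzoyl)-5-oxofuran-2(5H)-ylidene]methyl}phenyl acetate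
Product: 17 2-bromo-4-{(Z)-[3-(4-acetoxy-3-bromophenyl)-4-[(S)-(3,5-dibromo-4-methoxyphenyl)(hydroxy)methyl]-5-oxofuran-2(5H)-ylidene]methyl}phenyl acetate
Conditions: (S)-2-methyl-CBS-oxazaborolidine (0.5 equiv), BH3·SMe2 (0.8 equiv), CH2Cl2, −30 °C; then MeOH, aqueous work-up
Reagents that add atoms: none
Why: Corey–Bakshi–Shibata reduction: the ketone should bind the catalyst boron through the lone pair on the side of the twisted furanone carbon, anti to the coplanar aryl group, so that the N-bound BH3 delivers hydride to the Re face; this is the sense that gives (R)-1-phenylethanol from acetophenone, named S here because the furanone carbon outranks the aryl group; borane reduces the ketone in 1,2-fashion and should leave lactone, acetates and conjugated alkenes alone.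

Step 10
Reactants: 17 2-bromo-4-{(Z)-[3-(4-acetoxy-3-bromophenyl)-4-[(S)-(3,5-dibromo-4-methoxyphenyl)(hydroxy)methyl]-5-oxofuran-2(5H)-ylidene]methyl}phenyl acetate
Product: 18 (Z)-5-(3-bromo-4-hydroxybenzylidene)-4-(3-bromo-4-hydroxyphenyl)-3-[(S)-(3,5-dibromo-4-methoxyphenyl)(hydroxy)methyl]furan-2(5H)-one
Conditions: K2CO3 (2.2 equiv), MeOH/THF, 0 °C; then AcOH to neutrality
Reagents that add atoms: none
Why: Zemplén-type base-mediated transesterification: methoxide should remove the two aryl acetates much faster than it attacks the conjugated enol lactone, the phenoxides that form deactivate the lactone further, and the cold basic medium avoids the acid-promoted ionisation of the carbinol that the free para-hydroxyaryl group would assist.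

**Compound list**

1 | 3,5-dibromo-4-methoxybenzaldehyde | COc1c(Br)cc(C=O)cc1Br | starting material
2 | 1,3-dibromo-5-(2-diazoethenyl)-2-methoxybenzene (diazoalkene, not isolated) | COc1c(Br)cc(C=C=[N+]=[N-])cc1Br | intermediate
3 | 1,3-dibromo-5-ethynyl-2-methoxybenzene | COc1c(Br)cc(C#C)cc1Br | intermediate
4 | lithium (3,5-dibromo-4-methoxyphenyl)acetylide (not isolated) | [Li]C#Cc1cc(Br)c(OC)c(Br)c1 | intermediate
5 | 3-(3,5-dibromo-4-methoxyphenyl)prop-2-ynoic acid | COc1c(Br)cc(C#CC(=O)O)cc1Br | intermediate
6 | 1-(3-bromo-4-hydroxyphenyl)ethan-1-one | CC(=O)c1ccc(O)c(Br)c1 | starting material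
7 | 4-acetyl-2-bromophenyl acetate | CC(=O)Oc1ccc(C(C)=O)cc1Br | intermediate
8 | 2-bromo-4-(bromoacetyl)phenyl acetate | CC(=O)Oc1ccc(C(=O)CBr)cc1Br | intermediate
9 | 2-(4-acetoxy-3-bromophenyl)-2-oxoethyl 3-(3,5-dibromo-4-methoxyphenyl)prop-2-ynoate | COc1c(Br)cc(C#CC(=O)OCC(=O)c2ccc(OC(C)=O)c(Br)c2)cc1Br | intermediate
10 | 2-bromo-4-[7-(3,5-dibromo-4-methoxyphenyl)-2-oxo-3,6-dioxabicyclo[3.2.0]hept-1(7)-en-5-yl]phenyl acetate (racemic 2H-oxete fused across C3–C4 of the lactone, not isolated) | CC(=O)Oc1ccc(C23COC(=O)C2=C(c2cc(Br)c(OC)c(Br)c2)O3)cc1Br | intermediate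
11 | 2-bromo-4-[4-(3,5-dibromo-4-methoxybenzoyl)-5-oxo-2,5-dihydrofuran-3-yl]phenyl acetate | COc1c(Br)cc(C(=O)C2=C(c3ccc(OC(C)=O)c(Br)c3)COC2=O)cc1Br | intermediate
12 | 3-bromo-4-hydroxybenzaldehyde | O=Cc1ccc(O)c(Br)c1 | starting material
13 | 2-bromo-4-formylphenyl acetate | CC(=O)Oc1ccc(C=O)cc1Br | intermediate
14 | 2-bromo-4-[5-(tert-butyldimethylsilyloxy)-4-(3,5-dibromo-4-methoxybenzoyl)furan-3-yl]phenyl acetate (not isolated) | CC(=O)Oc1ccc(-c2coc(O[Si](C)(C)C(C)(C)C)c2C(=O)c2cc(Br)c(OC)c(Br)c2)cc1Br | intermediate
15 | 2-bromo-4-{2-[(4-acetoxy-3-bromophenyl)(tert-butyldimethylsilyloxy)methyl]-4-(3,5-dibromo-4-methoxybenzoyl)-5-oxo-2,5-dihydrofuran-3-yl}phenyl acetate (racemic mixture of diastereomers, not isolated) | COc1c(Br)cc(C(=O)C2=C(c3ccc(OC(C)=O)c(Br)c3)C(C(O[Si](C)(C)C(C)(C)C)c3ccc(OC(C)=O)c(Br)c3)OC2=O)cc1Br | intermediate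
16 | 2-bromo-4-{(Z)-[3-(4-acetoxy-3-bromophenyl)-4-(3,5-dibromo-4-methoxybenzoyl)-5-oxofuran-2(5H)-ylidene]methyl}phenyl acetate | COc1c(Br)cc(C(=O)C2=C(c3ccc(OC(C)=O)c(Br)c3)/C(=C/c3ccc(OC(C)=O)c(Br)c3)OC2=O)cc1Br | intermediate
17 | 2-bromo-4-{(Z)-[3-(4-acetoxy-3-bromophenyl)-4-[(S)-(3,5-dibromo-4-methoxyphenyl)(hydroxy)methyl]-5-oxofuran-2(5H)-ylidene]methyl}phenyl acetate | COc1c(Br)cc([C@H](O)C2=C(c3ccc(OC(C)=O)c(Br)c3)/C(=C/c3ccc(OC(C)=O)c(Br)c3)OC2=O)cc1Br | intermediate
18 | (Z)-5-(3-bromo-4-hydroxybenzylidene)-4-(3-bromo-4-hydroxyphenyl)-3-[(S)-(3,5-dibromo-4-methoxyphenyl)(hydroxy)methyl]furan-2(5H)-one | COc1c(Br)cc([C@H](O)C2=C(c3ccc(O)c(Br)c3)/C(=C/c3ccc(O)c(Br)c3)OC2=O)cc1Br | target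

**Step count and risks**

Total steps: 10. Longest linear sequence: 7 (steps 1, 2, 5, 6, 8, 9, 10, or equally steps 3, 4, 5, 6, 8, 9, 10).

Steps most likely to fail:

1. Step 6 (proposed new method). The electron-poor alkynoate may be too weak a π-nucleophile to engage the protonated ketone, so that no ring closure occurs, or closure through the enolised methylene onto the alkynoate may compete. Fallback from 9, by known chemistry: gold-catalysed hydration of the alkynoate (Ph3PAuCl/AgSbF6, 5 mol % each, wet 1,4-dioxane, 60 °C), with the ester carbonyl directing oxygen to the β-carbon, should give the β-keto ester 2-(4-acetoxy-3-bromophenyl)-2-oxoethyl 3-(3,5-dibromo-4-methoxyphenyl)-3-oxopropanoate F1. Intramolecular Knoevenagel condensation of its active methylene onto the aryl ketone (Et3N, CH2Cl2, rt) then closes the same C3–C4 bond and returns to the route at 11.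

2. Step 9. Facial selectivity may be poor or reversed, because the two ketone substituents (a coplanar aryl group and a twisted, fully substituted alkenyl carbon) are not differentiated as clearly as aryl and alkyl. Fallback from 16, through resolution instead of asymmetric catalysis: Luche reduction (NaBH4, CeCl3·7H2O, MeOH/THF, −78 °C) should give the racemic carbinol 2-bromo-4-{(Z)-[3-(4-acetoxy-3-bromophenyl)-4-[(3,5-dibromo-4-methoxyphenyl)(hydroxy)methyl]-5-oxofuran-2(5H)-ylidene]methyl}phenyl acetate F2. Esterification with (S)-2-methoxy-2-phenylacetic acid (EDC·HCl, DMAP cat., CH2Cl2) gives two diastereomeric esters separable on silica, whose carbinol configuration can be assigned from the shielding pattern of the methoxyphenylacetate group: the (S)-carbinol (S)-2-methoxy-2-phenylacetate F3 and the discarded (R)-carbinol (S)-2-methoxy-2-phenylacetate F4. Treatment of F3 with K2CO3 in MeOH at 0 °C removes all three ester groups and returns to the route at 18.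

3. Step 8. The push–pull 3-aroyl-2-silyloxyfuran may add sluggishly to the aldehyde, and partial loss of aryl acetates or incomplete elimination may occur under DBU. Fallback from 11, by a Wittig approach instead of an aldol condensation: radical bromination at C5, the only allylic, oxygen-bearing C–H position (NBS, AIBN cat., PhCF3, 80 °C), should give 2-bromo-4-[2-bromo-4-(3,5-dibromo-4-methoxybenzoyl)-5-oxo-2,5-dihydrofuran-3-yl]phenyl acetate F5. Displacement with PPh3 (toluene, 60 °C) gives the phosphonium bromide [3-(4-acetoxy-3-bromophenyl)-4-(3,5-dibromo-4-methoxybenzoyl)-5-oxo-2,5-dihydrofuran-2-yl]triphenylphosphonium bromide F6. Its stabilised ylide (Et3N, CH2Cl2, rt) should olefinate aldehyde 13 and return to the route at 16, with iodine-catalysed equilibration to the Z isomer if needed.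

Further compounds
F1 | step 6 | 2-(4-acetoxy-3-bromophenyl)-2-oxoethyl 3-(3,5-dibromo-4-methoxyphenyl)-3-oxopropanoate | COc1c(Br)cc(C(=O)CC(=O)OCC(=O)c2ccc(OC(C)=O)c(Br)c2)cc1Br
F2 | step 9 | racemic 2-bromo-4-{(Z)-[3-(4-acetoxy-3-bromophenyl)-4-[(3,5-dibromo-4-methoxyphenyl)(hydroxy)methyl]-5-oxofuran-2(5H)-ylidene]methyl}phenyl acetate | COc1c(Br)cc(C(O)C2=C(c3ccc(OC(C)=O)c(Br)c3)/C(=C/c3ccc(OC(C)=O)c(Br)c3)OC2=O)cc1Br
F3 | step 9 | (S)-[(Z)-4-(4-acetoxy-3-bromophenyl)-5-(4-acetoxy-3-bromobenzylidene)-2-oxo-2,5-dihydrofuran-3-yl](3,5-dibromo-4-methoxyphenyl)methyl (S)-2-methoxy-2-phenylacetate | COc1c(Br)cc([C@H](OC(=O)[C@@H](OC)c2ccccc2)C2=C(c3ccc(OC(C)=O)c(Br)c3)/C(=C/c3ccc(OC(C)=O)c(Br)c3)OC2=O)cc1Br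
F4 | step 9 | (R)-[(Z)-4-(4-acetoxy-3-bromophenyl)-5-(4-acetoxy-3-bromobenzylidene)-2-oxo-2,5-dihydrofuran-3-yl](3,5-dibromo-4-methoxyphenyl)methyl (S)-2-methoxy-2-phenylacetate | COc1c(Br)cc([C@@H](OC(=O)[C@@H](OC)c2ccccc2)C2=C(c3ccc(OC(C)=O)c(Br)c3)/C(=C/c3ccc(OC(C)=O)c(Br)c3)OC2=O)cc1Br
F5 | step 8 | 2-bromo-4-[2-bromo-4-(3,5-dibromo-4-methoxybenzoyl)-5-oxo-2,5-dihydrofuran-3-yl]phenyl acetate (racemic) | COc1c(Br)cc(C(=O)C2=C(c3ccc(OC(C)=O)c(Br)c3)C(Br)OC2=O)cc1Br
F6 | step 8 | [3-(4-acetoxy-3-bromophenyl)-4-(3,5-dibromo-4-methoxybenzoyl)-5-oxo-2,5-dihydrofuran-2-yl]triphenylphosphonium bromide (racemic) | COc1c(Br)cc(C(=O)C2=C(c3ccc(OC(C)=O)c(Br)c3)C([P+](c3ccccc3)(c3ccccc3)c3ccccc3)OC2=O)cc1Br.[Br-]
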